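(The readings come from a simulation on assumed constants, and the scatter is random.)

Count what the partner can pay for before reading any curve.

| flask | starting material | partner | temperature | remark | time |
|---|---|---|---|---|---|
| autumn | 0.20 mM (fed, over 15 s) | 0.10 mM | 20 °C | run made earlier |  |
| spring | 0.20 mM (fed, over 15 s) | 0.36 mM | 31 °C | run made earlier |  |
| cedar | 0.20 mM (fed, over 15 s) | 0.400 mM | 25 °C |  | 6.0 min |
| ash | 0.20 mM | 0.200 mM | 25 °C | everything together at the start | 6.0 min |

| autumn: time / min | autumn: bis adduct / % | spring: time / min | spring: bis adduct / % |
|---|---|---|---|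
| 0.500 | 0.3 | 0.500 | 3.0 |
| 0.667 | 0.3 | 0.667 | 3.0 |
| 1.00 | 1.5 | 1.00 | 4.3 |
| 1.50 | 2.0 | 1.50 | 4.7 |
| 2.50 | 1.7 | 2.50 | 5.2 |
| 4.00 | 1.8 | 4.00 | 7.1 |
| 6.00 | 1.9 | 6.00 | 6.9 |

(each reading ± 0.5 percentage points)

* the flask that ends with the higher amount of bis adduct, in percent of the starting material charged, or "neither" when 2 percentage points or less lies between them (cedar / ash / neither)
* final bis adduct, as a percentage of the starting material charged, in cedar
* final bis adduct, as a percentage of the starting material charged, in ash

I build the flask one process at a time, and I suppose that bis adduct costs two partner per starting material. With that main step alone the number is the ceiling Y = c_B/(2 c_A), where c_B is the partner and c_A the starting material charged, which gives 100% in cedar and 50.0% in ash. Adding a mono adduct on the way, each one holding a partner and giving no bis adduct, puts the number below Y by an amount the readings do not give. Adding the rest, a loss that I suppose from the levelling of the readings, I stop counting steps and read: the last spring reading is 6.9% against a ceiling of 90.0%. So I carry s, the catch share, meaning the part of the charged partner that ends in bis adduct: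

s = 2 y c_A / c_B: autumn 7.60%, spring 7.67%, mean 7.63%

These are readings, each y good to 0.5 percentage points, and the two runs differ in charge and temperature, yet their shares stand close. My reckoning for 25 °C is then:

y = s Y: cedar 7.63%, ash 3.82%

Equal shares make cedar twice ash, a lead of 3.8 points, more than the margin of 2 points.

The forecast says cedar, with 6.5% in cedar, lower than my figure, and 3.5% in ash, on the ground that “Bis therefore scales with the partner left over after the first addition.”

The flask gives cedar, with 12.3% in cedar and 5.90% in ash.

    starting material + partner → mono adduct (k = 46.0 M⁻¹ s⁻¹, Ea = 43.0 kJ mol⁻¹)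
    partner + mono adduct → bis adduct (k = 120 M⁻¹ s⁻¹, Ea = 36.0 kJ mol⁻¹)
    partner + bis adduct → tris adduct (k = 63.0 M⁻¹ s⁻¹, Ea = 39.0 kJ mol⁻¹)
    partner → decomposed reagent (k = 0.0140 s⁻¹, Ea = 78.0 kJ mol⁻¹)
    partner ⇌ dormant form (K = 8.20, k = 0.0190 s⁻¹, Ea = 91.0 kJ mol⁻¹, ΔH = 15.0 kJ mol⁻¹)
    (constants at 25 °C)

The share comes back as 12.3% in cedar and 11.8% in ash, close to each other but above the carried 7.63%. In the neighbour flask, like ash with 0.50 mM of partner, it is 15.2%. Of the two settings that part ash from cedar, the partner charge has the larger effect on ash, though it is not the whole of the gap: ash given the partner of cedar stands at 15.1% instead of 5.90%, and ash with its starting material fed as in cedar stands at 4.58%.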